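**Strategy.** The route rests on cutting ring A at C1–C6 and C2–C3. A [4+2] cycloaddition of 3,5-dibromo-2-pyrone with a push–pull alkyne, followed by loss of CO2, builds the benzene ring in one operation. The ring arrives with the diaryl ether, both bromines and a boron placeholder for the hydroxyl in place. The step exploits the C3(Br)–C4(H)–C5(Br)–C6(H) run of ring A, which maps onto C3–C6 of the pyrone; the halogens thus arrive meta to the C1 oxygen, positions that direct halogenation of a phenol does not reach. The precursor is an ethyne bearing the 2,4-dibromophenoxy group (ring B) on one carbon and a pinacol boronate on the other. Oxidation of C–B and para-chlorination at C4 finish the synthesis.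

Key step: step 6

Remark: ring A is numbered C1 (OH), C2 (O-aryl), C3 (Br), C4 (Cl), C5 (Br), C6 (H), and ring B is the 2,4-dibromophenyl group. 3,5-Dibromo-2-fluorobenzaldehyde, used only in a fallback, is taken to be commercially available.

**Step 1**
Reactants: 1 2,4-dibromophenol; 2 vinyl acetate
Product: 3 2,4-dibromo-1-(ethenyloxy)benzene
Conditions: [Ir(cod)Cl]2 (1 mol %), Na2CO3 (0.6 equiv), vinyl acetate (2 equiv), PhMe, 100 °C
Reagents that add atoms: vinyl acetate (2), CC(=O)OC=C
Why: Iridium-catalysed transfer vinylation of a phenol (transvinylation), in which the aryloxide adds to the metal-bound vinyl ester and acetate leaves, under conditions that should not touch the aryl C–Br bonds.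

**Step 2**
Reactants: 3 2,4-dibromo-1-(ethenyloxy)benzene
Product: 5 (Z)-2,4-dibromo-1-[(2-bromoethenyl)oxy]benzene, via 2,4-dibromo-1-(1,2-dibromoethoxy)benzene 4 (not isolated)
Conditions: Br2 (1.0 equiv), CH2Cl2, -78 °C; then DBU (1.5 equiv), -78 °C → rt
Reagents that add atoms: bromine, BrBr
Why: Electrophilic addition of Br2 to the enol ether C=C, which is far more reactive than the twice-deactivated arene, then dehydrobromination by loss of the labile bromide next to oxygen and a hydrogen from the CH2Br carbon, the sequence used for 2-haloglycals and β-bromovinyl ethers; the alkene geometry is not critical because either isomer should converge on the alkyne in step 3.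

**Step 3**
Reactants: 5 (Z)-2,4-dibromo-1-[(2-bromoethenyl)oxy]benzene
Product: 6 2,4-dibromo-1-(ethynyloxy)benzene
Conditions: KOtBu (2.2 equiv), THF, -78 → 0 °C; aq. NH4Cl; used at once
Reagents that add atoms: none
Why: Base-induced anti E2 dehydrobromination of a β-bromo enol ether whose O–CH hydrogen is trans to bromine, the classical entry to aryloxyacetylenes; tert-butoxide should neither exchange nor displace aryl bromides at this temperature.

**Step 4**
Reactants: 6 2,4-dibromo-1-(ethynyloxy)benzene; 7 2-isopropoxy-4,4,5,5-tetramethyl-1,3,2-dioxaborolane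
Product: 10 2-[(2,4-dibromophenoxy)ethynyl]-4,4,5,5-tetramethyl-1,3,2-dioxaborolane, via lithium (2,4-dibromophenoxy)ethynide 8 (not isolated), via lithium alkynyl(isopropoxy)borate 9 (not isolated)
Conditions: LiN(SiMe3)2 (1.05 equiv), THF, -78 °C; then 7 (1.1 equiv), -78 °C; then HCl in Et2O (1.05 equiv), -78 °C → rt; filtered and concentrated under Ar, used crude
Reagents that add atoms: 2-isopropoxy-4,4,5,5-tetramethyl-1,3,2-dioxaborolane (7), CC(C)OB1OC(C)(C)C(C)(C)O1
Why: Deprotonation–borylation of a terminal alkyne, in which the silylamide removes the acetylenic proton without the bromine–lithium exchange an alkyllithium would cause, the acetylide adds to the boron ester, and anhydrous acid removes isopropoxide from the ate complex, the standard synthesis of alkynyl pinacol boronates.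

**Step 5**
Reactants: 11 coumalic acid
Product: 13 3,5-dibromo-2H-pyran-2-one, via 5-bromo-2H-pyran-2-one 12 (not isolated)
Conditions: N-bromosuccinimide (2.5 equiv), LiOAc (1.2 equiv), MeCN/H2O 9:1, rt
Reagents that add atoms: N-bromosuccinimide, O=C1CCC(=O)N1Br
Why: Halodecarboxylation (ipso-bromination at C5 of the carboxylate with loss of CO2) followed by electrophilic bromination at C3, a known one-pot preparation of this pyrone.

**Step 6**
Reactants: 10 2-[(2,4-dibromophenoxy)ethynyl]-4,4,5,5-tetramethyl-1,3,2-dioxaborolane; 13 3,5-dibromo-2H-pyran-2-one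
Product: 15 2-[3,5-dibromo-2-(2,4-dibromophenoxy)phenyl]-4,4,5,5-tetramethyl-1,3,2-dioxaborolane, via bridged lactone cycloadduct 14 (not isolated)
Conditions: 13 (1.5 equiv), PhMe, 110 °C, sealed tube, Ar
Reagents that add atoms: none
Why: The electron-rich triple bond adds suprafacially to the C3–C6 diene of the pyrone ([4+2], inverse electron demand), and the resulting bicyclic lactone 14 expels CO2 in a cycloreversion that leaves ring A aromatic. The closest known reaction type is the thermal cycloaddition–decarboxylation of 2-pyrones, brominated ones included, with alkynyl pinacol boronates to give arylboronates. Ring A is closed by intermolecular cycloaddition, the bonds C2–C3 and C1–C6 forming together, and no further ring closure is needed. No stereocentre is set, since both bridgehead carbons of 14 end up sp2. The step needs regiocontrol, and the alkyne should provide it: oxygen lone-pair donation and the vacant boron orbital polarise the triple bond in the same sense, so the boron-bearing carbon is the nucleophilic terminus and should bond to C6, the electrophilic end of the pyrone beside the ring oxygen, while the aryloxy carbon bonds to C3, the orientation enol ethers show with this diene. That places boron next to C6–H and the aryl ether next to C3–Br, and the C–Br and C–B bonds should be spectators at this temperature.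

**Step 7**
Reactants: 15 2-[3,5-dibromo-2-(2,4-dibromophenoxy)phenyl]-4,4,5,5-tetramethyl-1,3,2-dioxaborolane
Product: 17 3,5-dibromo-2-(2,4-dibromophenoxy)phenol, via aryl pinacol borate 16 (not isolated)
Conditions: 30% aq. H2O2, 2 M NaOH, THF, 0 °C → rt; then 1 M HCl
Reagents that add atoms: hydrogen peroxide, OO
Why: Oxidation of an arylboronate with alkaline hydrogen peroxide, in which hydroperoxide adds to boron, the aryl group shifts from boron to oxygen and the borate is hydrolysed, leaving the aryl bromides and the diaryl ether untouched.

**Step 8**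
Reactants: 17 3,5-dibromo-2-(2,4-dibromophenoxy)phenol
Product: 18 3,5-dibromo-4-chloro-2-(2,4-dibromophenoxy)phenol (target)
Conditions: SO2Cl2 (1.0 equiv), Ph2S (cat.), AlCl3 (cat.), CH2Cl2, 0 °C → rt
Reagents that add atoms: sulfuryl chloride, O=S(=O)(Cl)Cl
Why: Electrophilic aromatic chlorination directed by the free hydroxyl, in which the sulfide/AlCl3 system makes SO2Cl2 para-selective so that chlorine should enter at C4 between the two bromines (as in the chlorination of 3,5-disubstituted phenols) and not at C6, while ring B, a twice-brominated aryl ether without a free hydroxyl, is much less reactive.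

**Compound list**

1 | 2,4-dibromophenol | Oc1ccc(Br)cc1Br | starting material
2 | vinyl acetate | CC(=O)OC=C | starting material
3 | 2,4-dibromo-1-(ethenyloxy)benzene | C=COc1ccc(Br)cc1Br | intermediate
4 | 2,4-dibromo-1-(1,2-dibromoethoxy)benzene (racemic, not isolated) | BrCC(Br)Oc1ccc(Br)cc1Br | intermediate
5 | (Z)-2,4-dibromo-1-[(2-bromoethenyl)oxy]benzene | Br/C=C\Oc1ccc(Br)cc1Br | intermediate
6 | 2,4-dibromo-1-(ethynyloxy)benzene | C#COc1ccc(Br)cc1Br | intermediate
7 | 2-isopropoxy-4,4,5,5-tetramethyl-1,3,2-dioxaborolane | CC(C)OB1OC(C)(C)C(C)(C)O1 | starting material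
8 | lithium (2,4-dibromophenoxy)ethynide (not isolated) | [Li+].[C-]#COc1ccc(Br)cc1Br | intermediate
9 | lithium [(2,4-dibromophenoxy)ethynyl](isopropoxy)(pinacolato)borate (not isolated) | [Li+].CC(C)O[B-]1(C#COc2ccc(Br)cc2Br)OC(C)(C)C(C)(C)O1 | intermediate
10 | 2-[(2,4-dibromophenoxy)ethynyl]-4,4,5,5-tetramethyl-1,3,2-dioxaborolane | CC1(C)OB(C#COc2ccc(Br)cc2Br)OC1(C)C | intermediate
11 | coumalic acid (2-oxo-2H-pyran-5-carboxylic acid) | O=C(O)C1=COC(=O)C=C1 | starting material
12 | 5-bromo-2H-pyran-2-one (not isolated) | O=C1OC=C(Br)C=C1 | intermediate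
13 | 3,5-dibromo-2H-pyran-2-one | O=C1OC=C(Br)C=C1Br | intermediate
14 | 4,7-dibromo-5-(2,4-dibromophenoxy)-6-(4,4,5,5-tetramethyl-1,3,2-dioxaborolan-2-yl)-2-oxabicyclo[2.2.2]octa-5,7-dien-3-one (racemic, bridgehead configuration fixed by the bicycle, not isolated) | O=C1OC2C(Br)=CC1(Br)C(Oc3ccc(Br)cc3Br)=C2B4OC(C)(C)C(C)(C)O4 | intermediate
15 | 2-[3,5-dibromo-2-(2,4-dibromophenoxy)phenyl]-4,4,5,5-tetramethyl-1,3,2-dioxaborolane | CC1(C)OB(OC1(C)C)c1cc(Br)cc(Br)c1Oc1ccc(Br)cc1Br | intermediate
16 | 2-[3,5-dibromo-2-(2,4-dibromophenoxy)phenoxy]-4,4,5,5-tetramethyl-1,3,2-dioxaborolane (not isolated) | CC1(C)OB(Oc2cc(Br)cc(Br)c2Oc2ccc(Br)cc2Br)OC1(C)C | intermediate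
17 | 3,5-dibromo-2-(2,4-dibromophenoxy)phenol | Oc1cc(Br)cc(Br)c1Oc1ccc(Br)cc1Br | intermediate
18 | 3,5-dibromo-4-chloro-2-(2,4-dibromophenoxy)phenol | Oc1cc(Br)c(Cl)c(Br)c1Oc1ccc(Br)cc1Br | target

**Step count and risks**

Total step count: 8. Longest linear sequence: 7 (steps 1, 2, 3, 4, 6, 7, 8).

Steps most likely to fail:

1. Step 6. Thermal oligomerisation of the push–pull alkyne may outrun the cycloaddition, or the alkyne may add in the opposite orientation, or the C–B bond may be lost at the temperature needed. Fallback: the fallback sets out from 2,4-dibromophenol 1 and assembles the diaryl ether by substitution instead of cycloaddition. Nucleophilic aromatic substitution on 3,5-dibromo-2-fluorobenzaldehyde (K2CO3, DMF, 90 °C), where the fluoride is activated by the ortho formyl group, would give 3,5-dibromo-2-(2,4-dibromophenoxy)benzaldehyde F1. Baeyer–Villiger oxidation (mCPBA, CH2Cl2, rt), with the ortho oxygen substituent favouring aryl migration, would give 3,5-dibromo-2-(2,4-dibromophenoxy)phenyl formate F2. Methanolysis (K2CO3, MeOH, rt) would then rejoin the route at phenol 17.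

2. Step 4. Protodeboronation at the electron-rich boron-bearing alkyne carbon, or hydration of the triple bond, may occur during the acid quench and isolation, and metalation by the silylamide may be incomplete. Fallback: the fallback sets out from alkyne 6 and replaces metalation by a catalytic C–H borylation free of strong base and acid. Dehydrogenative borylation with pinacolborane, catalysed by a cyclic (alkyl)(amino)carbene complex of monovalent copper, (CAAC)CuOTf, with catalytic Et3N in benzene at rt, should give boronate 10 directly, where it rejoins the route. This fallback makes no new compound (F0).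

3. Step 8. Chlorination may be poorly site-selective, with attack at C6 ortho to the hydroxyl competing with C4, and a second chlorination may follow. Fallback: the fallback sets out from phenol 17 and shields C6 with a bulky protecting group. Silylation (iPr3SiCl, imidazole, DMF, rt) would give [3,5-dibromo-2-(2,4-dibromophenoxy)phenoxy]tri(propan-2-yl)silane F3, whose silyl group lies over C6. Chlorination with N-chlorosuccinimide and catalytic ZrCl4 in CH2Cl2 should then go para to the silyloxy group and give [3,5-dibromo-4-chloro-2-(2,4-dibromophenoxy)phenoxy]tri(propan-2-yl)silane F4. Desilylation (Bu4NF, THF, 0 °C) would rejoin the route at target 18.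

**Further compounds**

F1 | step 6 | 3,5-dibromo-2-(2,4-dibromophenoxy)benzaldehyde | O=Cc1cc(Br)cc(Br)c1Oc1ccc(Br)cc1Br
F2 | step 6 | 3,5-dibromo-2-(2,4-dibromophenoxy)phenyl formate | O=COc1cc(Br)cc(Br)c1Oc1ccc(Br)cc1Br
F0 | step 4 | none | none
F3 | step 8 | [3,5-dibromo-2-(2,4-dibromophenoxy)phenoxy]tri(propan-2-yl)silane | CC(C)[Si](Oc1cc(Br)cc(Br)c1Oc1ccc(Br)cc1Br)(C(C)C)C(C)C
F4 | step 8 | [3,5-dibromo-4-chloro-2-(2,4-dibromophenoxy)phenoxy]tri(propan-2-yl)silane | CC(C)[Si](Oc1cc(Br)c(Cl)c(Br)c1Oc1ccc(Br)cc1Br)(C(C)C)C(C)C
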